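Compound numbers used throughout: 1–16 as in the compound list; the target is 16.

## The problem

Target 16 is a depside. The carboxyl of a 2,4-dimethoxy-6-propylbenzoyl unit (ring B) is esterified with the C4 oxygen of 2,4-dihydroxy-6-pentylbenzoic acid (ring A), whose C2 hydroxyl and C1 carboxyl remain free. There is no stereocentre, so the difficulties are regiochemistry and functional-group tolerance. The two sp3 centres that appear on the way (C1 and C6 of dione 10) are erased on aromatization and control nothing. Ring A has a 1,2,4,6-substitution pattern that electrophilic substitution of a resorcinol does not deliver cleanly, so the ring is better built with its substituents already in place. Only O4 of the two ring A oxygens may be acylated, and the acyl donor is a di-ortho-substituted, electron-rich benzoic acid that resists ordinary esterification. The finished molecule holds an aryl ester that hydroxide or alkoxide would cleave and a resorcylic acid that decarboxylates when heated in acid. The ring A carboxyl therefore needs a protecting group that leaves under neutral conditions. The enabling feature is that C1 (carboxyl), C2 (oxygen), C4 (oxygen) and C6 (pentyl) of ring A map atom for atom onto a 2,4-dioxo-6-alkylcyclohexane-1-carboxylate. C1–C3 with the ester are an acetoacetate and C4–C6 with the pentyl chain are an oct-2-enoate, so every ring bond can be made by enolate chemistry before a dehydrogenation reveals the arene.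

## Retrosynthesis

**16 from 15.** The last cut is the O–benzyl bond of the ring A ester. A benzyl ester is chosen over methyl or tert-butyl because it is removed by hydrogenolysis, which leaves the depside ester intact and does not expose the resorcylic acid to hot acid. The forward reaction only has to leave two arenes, two methyl ethers and an aryl ester untouched.

**15 from 13 and 5.** The depside C(=O)–O bond is cut next, giving benzyl 2,4-dihydroxy-6-pentylbenzoate 13 and acid 5. The two phenols of 13 are already unlike: the C2 hydroxyl is hydrogen-bonded to the ester carbonyl and crowded by it, the C4 hydroxyl is free. The neighbouring option is to acylate the C4 enol oxygen of dione 10 before aromatization. It was set aside because it relies on an enol-ester regioselectivity and on dehydrogenating a vinylogous anhydride, both less secure than acylating a chelation-differentiated resorcylate; it is kept as a reserve. The forward reaction must activate a hindered acid, done here through mixed trifluoroacetic anhydride 14.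

**13 from 10.** Adding two hydrogens to ring A leads back to dione 10. This removes all aromatic substitution chemistry from ring A. The forward step is a dehydrogenation by bromination and dehydrobromination through bromides 11 and 12, which must not brominate the product ring or harm the benzyl ester.

**10 from 8 and 7 (key disconnection).** The ring is opened at C1–C6 (retro-Michael) and C3–C4 (retro-Claisen), through open-chain adduct 9, giving benzyl acetoacetate 8 and benzyl (E)-oct-2-enoate 7. The neighbouring cut at C1–C6 and C2–C3 (a malonate with an enone) gives the same dione and is equally short. The acetoacetate pairing is preferred because the donor is more acidic, the enoate is less prone to self-condensation than a methyl vinyl ketone, and the C1 ester is a spectator throughout. The simplification is large: a tetrasubstituted ring becomes two acyclic esters. The forward reaction needs the Michael donor to be the doubly activated carbon and the ring to close through the methyl ketone enolate. Both esters are benzyl so that alkoxide exchange cannot scramble the ester that must survive to the end.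

**7 from 6.** The benzyl–oxygen bond of the enoate is cut to commercial (E)-oct-2-enoic acid 6; the forward step is a plain carboxylate benzylation.

**5 from 4, 4 from 2, 2 from 1.** The acid is traced to aldehyde 4 (chlorite oxidation). Aldehyde 4 is cut at the aryl–CHO bond to 1,3-dimethoxy-5-propylbenzene 2, with Vilsmeier–Haack formylation via iminium salt 3. Arene 2 is cut at the aryl–propyl bond to 1-bromo-3,5-dimethoxybenzene 1, with nickel-catalysed coupling to a propyl Grignard reagent. Formylation is preferred to directed lithiation of 2, which would attack between the two methoxy groups and give the wrong isomer. The formylation must go ortho to propyl and para to a methoxy group, which is the normal outcome for 5-alkylresorcinol dimethyl ethers.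

## Roads not taken

**Alternative 1:** Ring B acid by aryne carbomagnesiation.
- Cut: the aryl–propyl and aryl–carboxyl bonds of 2,4-dimethoxy-6-propylbenzoic acid A3 (identical with acid 5) are removed together. This leads to 3,5-dimethoxybenzyne A2, generated from 2-iodo-3,5-dimethoxyphenyl 4-methylbenzenesulfonate A1 by iodine–magnesium exchange and loss of the sulfonate.
- Forward key step: a propylmagnesium halide adds to the aryne carbon remote from the flanking methoxy group, and the new aryl–magnesium bond ortho to that methoxy group is quenched with CO2.
- Merits: two adjacent substituents are set in one flask, the methoxy group dictates the regiochemistry, and the carboxyl arrives at the correct oxidation level.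
- Weak points: A1 is not commercial, and making it means iodinating a 3,5-dimethoxyphenol derivative at one of three activated positions. Simple alkyl Grignard reagents are weaker aryne partners than heteroatom or aryl nucleophiles. The plan addresses only ring B and leaves ring A and the selective ester bond open.
- Comparison: from A1 it is one operation against three steps from bromide 1, so it is the more direct way to this acid once A1 is in hand. The chosen plan sets against this a commercial starting material and a formylation of well-established regiochemistry. The overall count does not fall once the preparation of A1 is included.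

**Alternative 2:** Biomimetic construction of ring B on the depside.
- Cut: the depside C–O bond and the C1–C6 bond of ring B.
- Forward key step: heating 6-(2,4-dioxoheptyl)-2,2-dimethyl-4H-1,3-dioxin-4-one A4 releases acylketene A5. The C4 phenol of benzyl 2-(benzyloxy)-4-hydroxy-6-pentylbenzoate A6 traps it, giving aryl 3,5,7-trioxodecanoate A7. Aldol condensation and aromatization then give benzyl 2-(benzyloxy)-4-[(2,4-dihydroxy-6-propylbenzoyl)oxy]-6-pentylbenzoate A8.
- Merits: the ester bond forms under neutral thermal conditions without a hindered acid, and ring B comes from acyclic material. Here it is better than the chosen plan, whose step 7 must force a di-ortho-substituted acid onto a phenol.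
- Weak points: ring A must still be made, and additionally protected at O2, to reach A6. In A7 the activated aryl ester can be attacked by an enol oxygen, expelling A6 and forming a pyrone. A8 carries two free ring B phenols where the target has methyl ethers, so a double O-methylation (one on a chelated, hindered hydroxyl, with base next to an aryl ester) and a double debenzylation follow.
- Comparison: this is the better plan for a congener with free ring B hydroxyls. For 16 it is longer and adds a base-mediated step on the finished depside, whereas the chosen plan carries the methyl ethers from a commercial arene.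

**Alternative 3:** Danheiser benzannulation for ring A.
- Cut: the C2–C3, C4–C5 and C1–C2 bonds of ring A.
- Forward key step: Wolff rearrangement of benzyl 3-(2-diazoacetyl)oct-2-enoate A9 gives vinylketene A10. This adds (ethynyloxy)triisopropylsilane A11 in a [2+2] cycloaddition, followed by four-electron ring opening, six-electron closure and tautomerization to benzyl 2-hydroxy-6-pentyl-4-(triisopropylsilyloxy)benzoate A12.
- Merits: the ring is formed regiospecifically at the arene oxidation level under neutral conditions, with no dehydrogenation. In that respect it is cleaner than step 6 of the chosen plan, which uses bromine on an electron-rich system.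
- Weak points: the oxygen left free in A12 is O2, the one that must not be acylated. A12 would have to be desilylated to 13, after which the same hydrogen-bond differentiation is used as in the chosen plan. A9 and A11 each need several steps (diazo transfer, ynol silyl ether synthesis), and the rearrangement needs photochemical or thermal activation of a diazo compound.
- Comparison: the chosen plan reaches 13 in two steps from 7 and 8 with ordinary reagents. It sets that brevity against the cleaner arene formation of the benzannulation.

Key step: step 5

Remark: compounds 9–12 are drawn as keto tautomers although they exist largely as enols, and 10 is racemic with one enantiomer drawn. Neither point affects the route, because both sp3 centres are lost in step 6.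

## Route

Step 1
Reactants: 1 1-bromo-3,5-dimethoxybenzene
Product: 2 1,3-dimethoxy-5-propylbenzene
Conditions: n-PrMgBr (1.3 equiv), NiCl2(dppp) (2 mol %), Et2O, 0 °C → reflux
Reagents that add atoms: propylmagnesium bromide, CCC[Mg]Br
Why: Kumada–Corriu coupling: oxidative addition of the aryl bromide to zerovalent nickel, transmetalation and reductive elimination; the chelating diphosphine dppp (1,3-bis(diphenylphosphino)propane) disfavours β-hydride elimination, so the primary alkyl group should be transferred without isomerization.

Step 2
Reactants: 2 1,3-dimethoxy-5-propylbenzene
Product: 4 2,4-dimethoxy-6-propylbenzaldehyde, via iminium chloride 3 (not isolated)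
Conditions: POCl3, DMF, 0 → 75 °C; then H2O, rt
Reagents that add atoms: N,N-dimethylformamide, CN(C)C=O; water, O
Why: Vilsmeier–Haack formylation: the chloroiminium ion attacks para to one methoxy group and ortho to the other (next to propyl), the site between the two methoxy groups being more hindered, as is usual for 5-alkylresorcinol dimethyl ethers. The two such positions are equivalent by symmetry, the product is deactivated towards a second formylation, and iminium salt 3 is hydrolysed on work-up.

Step 3
Reactants: 4 2,4-dimethoxy-6-propylbenzaldehyde
Product: 5 2,4-dimethoxy-6-propylbenzoic acid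
Conditions: NaClO2, NaH2PO4, 2-methyl-2-butene, t-BuOH/H2O, rt
Reagents that add atoms: sodium chlorite, [Na+].[O-]Cl=O
Why: Pinnick oxidation converts even hindered aryl aldehydes to acids and leaves the ethers alone; 2-methyl-2-butene scavenges the hypochlorous acid that would otherwise chlorinate the electron-rich ring.

Step 4
Reactants: 6 (E)-oct-2-enoic acid
Product: 7 benzyl (E)-oct-2-enoate
Conditions: BnBr, K2CO3, DMF, rt
Reagents that add atoms: benzyl bromide, BrCc1ccccc1
Why: SN2 O-alkylation of the potassium carboxylate with benzyl bromide; the conjugated E double bond is not affected under these mild conditions.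

Step 5
Reactants: 8 benzyl acetoacetate; 7 benzyl (E)-oct-2-enoate
Product: 10 benzyl (1RS,6SR)-2,4-dioxo-6-pentylcyclohexane-1-carboxylate (trans, racemic), via Michael adduct 9 (not isolated)
Conditions: KOtBu (1.1 equiv), t-BuOH/THF, rt → 80 °C; then 1 M HCl
Reagents that add atoms: none
Why: KOtBu converts 8 into its potassium enolate, whose doubly activated α-carbon (C1) adds to the β-carbon (C6) of enoate 7 in a Michael addition, giving adduct 9 after proton transfer. Equilibrium deprotonation of the acetyl methyl group (C3) then lets this ketone enolate attack the ester carbonyl C4 in an intramolecular Claisen condensation that expels benzyloxide. This closure is 6-exo-trig and forms the only ring of the step, the six-membered carbocycle of ring A. The released alkoxide deprotonates the new 1,3-dione at C3, and formation of this stabilized enolate pulls the reversible Michael and Claisen equilibria forward. The closest known reaction is the classical base-mediated condensation of acetoacetic esters with α,β-unsaturated esters to alkyl dihydroresorcylates, a sibling of the malonate–enone annulation used for 5-alkylresorcinols. C1 and C6 become stereocentres; C1 is epimerizable as part of a β-keto ester, so the trans isomer with both substituents equatorial should prevail under thermodynamic control, as a racemate, and both centres disappear in step 6. The selectivity needed is regiochemical: the α-carbon of 8 is by far the most acidic donor site, and among the enolates of 9 only the methyl ketone enolate can reach an ester through a six-membered transition state (every other pairing would give a four-membered ring), which fixes pentyl at C6 next to C1. Both esters are benzyl, so any alkoxide exchange during the reaction is degenerate.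

Step 6
Reactants: 10 benzyl (1RS,6SR)-2,4-dioxo-6-pentylcyclohexane-1-carboxylate
Product: 13 benzyl 2,4-dihydroxy-6-pentylbenzoate, via 3-bromo dione 11 (not isolated), via 5-bromo dione 12 (not isolated)
Conditions: Br2 (1.0 equiv), DMF, 0 °C; then 80 °C
Reagents that add atoms: none
Why: Bromination of the dione enol gives the C3 bromide 11; HBr relays the bromine to the α′-carbon C5 (12), hot DMF removes HBr across C5–C6, and the resulting cyclohexenedione tautomerizes to the resorcylate. This bromination–dehydrobromination is a known way to aromatize alkyl 6-alkyl-2,4-dioxocyclohexanecarboxylates; one equivalent of bromine and low-temperature addition are meant to limit nuclear bromination.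

Step 7
Reactants: 13 benzyl 2,4-dihydroxy-6-pentylbenzoate; 5 2,4-dimethoxy-6-propylbenzoic acid
Product: 15 benzyl 4-[(2,4-dimethoxy-6-propylbenzoyl)oxy]-2-hydroxy-6-pentylbenzoate, via mixed trifluoroacetic anhydride 14 (not isolated)
Conditions: (CF3CO)2O, toluene, rt
Reagents that add atoms: none
Why: Mixed-anhydride esterification: acid 5 and trifluoroacetic anhydride give 14, an acylium-like donor suited to a di-ortho-substituted, electron-rich acid. It should acylate the free C4 phenol of 13, because the C2 hydroxyl is held in a hydrogen bond to the ester carbonyl and shielded by it, which is the usual basis of regioselective depside formation.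

Step 8
Reactants: 15 benzyl 4-[(2,4-dimethoxy-6-propylbenzoyl)oxy]-2-hydroxy-6-pentylbenzoate
Product: 16 4-[(2,4-dimethoxy-6-propylbenzoyl)oxy]-2-hydroxy-6-pentylbenzoic acid
Conditions: H2 (1 atm), 10% Pd/C, EtOAc, rt
Reagents that add atoms: none
Why: Catalytic hydrogenolysis of the benzyl ester under neutral conditions; the aryl ester, the methyl ethers and both arenes are inert to hydrogen over palladium at room temperature, and a non-nucleophilic solvent excludes transesterification of the depside.

## Compound list

1 | 1-bromo-3,5-dimethoxybenzene | COc1cc(Br)cc(OC)c1 | starting material
2 | 1,3-dimethoxy-5-propylbenzene | CCCc1cc(OC)cc(OC)c1 | intermediate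
3 | N-[(2,4-dimethoxy-6-propylphenyl)methylidene]-N-methylmethanaminium chloride | CCCc1cc(OC)cc(OC)c1C=[N+](C)C.[Cl-] | intermediate
4 | 2,4-dimethoxy-6-propylbenzaldehyde | CCCc1cc(OC)cc(OC)c1C=O | intermediate
5 | 2,4-dimethoxy-6-propylbenzoic acid | CCCc1cc(OC)cc(OC)c1C(=O)O | intermediate
6 | (E)-oct-2-enoic acid | CCCCC/C=C/C(=O)O | starting material
7 | benzyl (E)-oct-2-enoate | CCCCC/C=C/C(=O)OCc1ccccc1 | intermediate
8 | benzyl acetoacetate (benzyl 3-oxobutanoate) | CC(=O)CC(=O)OCc1ccccc1 | starting material
9 | dibenzyl 2-acetyl-3-pentylpentanedioate (mixture of diastereomers) | CCCCCC(CC(=O)OCc1ccccc1)C(C(C)=O)C(=O)OCc1ccccc1 | intermediate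
10 | benzyl (1RS,6SR)-2,4-dioxo-6-pentylcyclohexane-1-carboxylate (trans, racemic; 1S,6R enantiomer drawn) | CCCCC[C@@H]1CC(=O)CC(=O)[C@H]1C(=O)OCc1ccccc1 | intermediate
11 | benzyl 3-bromo-2,4-dioxo-6-pentylcyclohexane-1-carboxylate (mixture of diastereomers) | CCCCCC1CC(=O)C(Br)C(=O)C1C(=O)OCc1ccccc1 | intermediate
12 | benzyl 5-bromo-2,4-dioxo-6-pentylcyclohexane-1-carboxylate (mixture of diastereomers) | CCCCCC1C(Br)C(=O)CC(=O)C1C(=O)OCc1ccccc1 | intermediate
13 | benzyl 2,4-dihydroxy-6-pentylbenzoate | CCCCCc1cc(O)cc(O)c1C(=O)OCc1ccccc1 | intermediate
14 | 2,4-dimethoxy-6-propylbenzoic trifluoroacetic anhydride | CCCc1cc(OC)cc(OC)c1C(=O)OC(=O)C(F)(F)F | intermediate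
15 | benzyl 4-[(2,4-dimethoxy-6-propylbenzoyl)oxy]-2-hydroxy-6-pentylbenzoate | CCCCCc1cc(OC(=O)c2c(CCC)cc(OC)cc2OC)cc(O)c1C(=O)OCc1ccccc1 | intermediate
16 | 4-[(2,4-dimethoxy-6-propylbenzoyl)oxy]-2-hydroxy-6-pentylbenzoic acid | CCCCCc1cc(OC(=O)c2c(CCC)cc(OC)cc2OC)cc(O)c1C(=O)O | target

## Step count and risks

Total: 8 steps. Longest linear sequence: 5 steps (steps 1, 2, 3, 7, 8; the ring A branch, steps 4, 5, 6, 7, 8, is equally long).

**Step 5 (key step).**
- Risk: the Michael addition is reversible and the Claisen closure depends on a small equilibrium concentration of the methyl ketone enolate of an α,α-disubstituted acetoacetate. The reaction may stall at the open-chain stage. Benzyloxide may also cleave the acetyl group of the adduct (retro-Claisen), and base may deconjugate the enoate to its unreactive β,γ-isomer.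
- Fallback: change the ring-closing bond while keeping the same dione. This fallback does not branch from an intermediate of the route; it replaces partners 7 and 8 by two purchased compounds. Dibenzyl malonate F1 and (E)-non-3-en-2-one F2 are combined with KOtBu in t-BuOH. Michael addition gives dibenzyl 2-(2-oxononan-4-yl)propanedioate F3, whose methyl ketone enolate closes onto one of the two geminal esters (forming C2–C3 instead of C3–C4). After acidification the route is rejoined at dione 10.

**Step 6.**
- Risk: nuclear bromination of the electron-rich resorcylate as it forms, and acid-promoted loss of the benzyl ester followed by decarboxylation in hot HBr/DMF.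
- Fallback: acylate first and dehydrogenate without halogen. Acid 5 is converted with oxalyl chloride and catalytic DMF into 2,4-dimethoxy-6-propylbenzoyl chloride F4. Starting from dione 10, its less hindered C4 enol oxygen is acylated with F4 (Et3N, CH2Cl2, 0 °C) to give benzyl trans-4-[(2,4-dimethoxy-6-propylbenzoyl)oxy]-2-oxo-6-pentylcyclohex-3-ene-1-carboxylate F5. DDQ in hot dioxane dehydrogenates F5 to the arene. This path bypasses 13 and step 7 and returns to the route at 15.

**Step 7.**
- Risk: acylation at the wrong site (the C2 oxygen, both oxygens, or a ring carbon of 13 by the acylium-like donor), and incomplete conversion because the acid is hindered.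
- Fallback: move from acidic mixed-anhydride activation to base-mediated phenoxide acylation. Starting from acid 5, 2,4-dimethoxy-6-propylbenzoyl chloride F6 is made with oxalyl chloride. It is added to 13 with K2CO3 in acetone, where the more acidic, unchelated C4 hydroxyl is ionized preferentially. The route is rejoined at 15.

**Step 1.**
- Risk: hydrodehalogenation or homocoupling in place of cross-coupling, or slow oxidative addition of the electron-rich bromide.
- Fallback: build the propyl chain by olefination, setting out from a purchased aldehyde instead of bromide 1. 3,5-Dimethoxybenzaldehyde F7 undergoes a Wittig reaction with the ylide from ethyltriphenylphosphonium bromide and KOtBu to give 1,3-dimethoxy-5-(prop-1-en-1-yl)benzene F8 as an E/Z mixture. Hydrogenation over 10% Pd/C returns to the route at 2.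

## Further compounds

F1 | step 5 | dibenzyl malonate | O=C(CC(=O)OCc1ccccc1)OCc1ccccc1
F2 | step 5 | (E)-non-3-en-2-one | CCCCC/C=C/C(C)=O
F3 | step 5 | dibenzyl 2-(2-oxononan-4-yl)propanedioate (racemic) | CCCCCC(CC(C)=O)C(C(=O)OCc1ccccc1)C(=O)OCc1ccccc1
F4 | step 6 | 2,4-dimethoxy-6-propylbenzoyl chloride | CCCc1cc(OC)cc(OC)c1C(Cl)=O
F5 | step 6 | benzyl trans-4-[(2,4-dimethoxy-6-propylbenzoyl)oxy]-2-oxo-6-pentylcyclohex-3-ene-1-carboxylate (racemic, one enantiomer drawn) | CCCCC[C@@H]1CC(OC(=O)c2c(CCC)cc(OC)cc2OC)=CC(=O)[C@H]1C(=O)OCc1ccccc1
F6 | step 7 | 2,4-dimethoxy-6-propylbenzoyl chloride | CCCc1cc(OC)cc(OC)c1C(Cl)=O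
F7 | step 1 | 3,5-dimethoxybenzaldehyde | COc1cc(C=O)cc(OC)c1
F8 | step 1 | 1,3-dimethoxy-5-(prop-1-en-1-yl)benzene (E/Z mixture) | CC=Cc1cc(OC)cc(OC)c1
A1 | alternative 1 | 2-iodo-3,5-dimethoxyphenyl 4-methylbenzenesulfonate | COc1cc(OC)c(I)c(OS(=O)(=O)c2ccc(C)cc2)c1
A2 | alternative 1 | 3,5-dimethoxybenzyne (1,2-didehydro-3,5-dimethoxybenzene) | COC1=CC(OC)=CC#C1
A3 | alternative 1 | 2,4-dimethoxy-6-propylbenzoic acid | CCCc1cc(OC)cc(OC)c1C(=O)O
A4 | alternative 2 | 6-(2,4-dioxoheptyl)-2,2-dimethyl-4H-1,3-dioxin-4-one | CCCC(=O)CC(=O)CC1=CC(=O)OC(C)(C)O1
A5 | alternative 2 | 3,5,7-trioxodec-1-en-1-one (acylketene) | CCCC(=O)CC(=O)CC(=O)C=C=O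
A6 | alternative 2 | benzyl 2-(benzyloxy)-4-hydroxy-6-pentylbenzoate | CCCCCc1cc(O)cc(OCc2ccccc2)c1C(=O)OCc1ccccc1
A7 | alternative 2 | benzyl 2-(benzyloxy)-6-pentyl-4-[(3,5,7-trioxodecanoyl)oxy]benzoate | CCCCCc1cc(OC(=O)CC(=O)CC(=O)CC(=O)CCC)cc(OCc2ccccc2)c1C(=O)OCc1ccccc1
A8 | alternative 2 | benzyl 2-(benzyloxy)-4-[(2,4-dihydroxy-6-propylbenzoyl)oxy]-6-pentylbenzoate | CCCCCc1cc(OC(=O)c2c(CCC)cc(O)cc2O)cc(OCc2ccccc2)c1C(=O)OCc1ccccc1
A9 | alternative 3 | benzyl 3-(2-diazoacetyl)oct-2-enoate | CCCCCC(=CC(=O)OCc1ccccc1)C(=O)C=[N+]=[N-]
A10 | alternative 3 | benzyl 3-(2-oxoethenyl)oct-2-enoate (vinylketene) | CCCCCC(C=C=O)=CC(=O)OCc1ccccc1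
A11 | alternative 3 | (ethynyloxy)triisopropylsilane | C#CO[Si](C(C)C)(C(C)C)C(C)C
A12 | alternative 3 | benzyl 2-hydroxy-6-pentyl-4-(triisopropylsilyloxy)benzoate | CCCCCc1cc(O[Si](C(C)C)(C(C)C)C(C)C)cc(O)c1C(=O)OCc1ccccc1
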